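**Retrosynthetic overview** (benzofuran numbering O1, C2, C3, C3a, C4–C7, C7a; ring A = benzo ring, ring B = catechol on C2, ring C = resorcinol on C3, ring D = phenol of the styryl arm)
1. Scirpusin A ⇒ global desilylation and E-selective olefination at C4 of a trans-2,3-diaryl-2,3-dihydrobenzofuran-4-carbaldehyde.
2. Key disconnection C3–C3a: the C3a–H bond of ring A is added across the C2=C3 double bond of an open, flat (Z)-aryl enol ether by chelation-assisted rhodium catalysis. This closes the only ring that has to be made (the five-membered O-heterocycle; the four benzene rings are bought) and creates both stereocentres in one operation.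
3. Enabling feature: C3a–H sits on ring A between C7a, whose oxygen O1 tethers the alkene, and C4. The C4 substituent, the first carbon of the stilbene bridge, can be carried as a formyl group masked as a chiral aldimine. The imine nitrogen holds rhodium at C3a–H, its aminoindane stereocentre picks the alkene face, and the same carbon later becomes the stilbene CH.
4. The syn addition gives the cis ring. The para-oxygenated ring B makes the C2–O1 bond reversibly ionisable, so acid moves C2 into the trans arrangement while C3 stays fixed.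
5. Enol ether ⇐ gold-catalysed anti addition of monosilylated 3,5-dihydroxybenzaldehyde to an electronically polarised diarylalkyne ⇐ Sonogashira coupling of rings B and C.

Key step: step 8

The sense of induction of the aminoindane auxiliary on this alkene is established in a first screen; whichever enantiomer of 1-aminoindane directs the insertion to the required alkene face is used in step 7.

Abbreviations: TBS = tert-butyldimethylsilyl (TBSO = its ether); coe = cis-cyclooctene; FcPCy2 = (dicyclohexylphosphino)ferrocene; IPr = 1,3-bis(2,6-diisopropylphenyl)imidazol-2-ylidene; DIC = diisopropylcarbodiimide.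

**Route**

Step 1
Reactants: 1 3,4-dihydroxybenzaldehyde
Product: 2 3,4-bis(TBSO)benzaldehyde
Conditions: TBSCl (2.4 equiv), imidazole, DMF, rt
Reagents that add atoms: tert-butyldimethylsilyl chloride, CC(C)(C)[Si](C)(C)Cl
Why: Standard silylation of phenols (TBSCl/imidazole) caps both catechol oxygens as fluoride-labile ethers that need neither acid nor hydrogenolysis at the end, and the aldehyde is inert to it.

Step 2
Reactants: 2 3,4-bis(TBSO)benzaldehyde
Product: 3 4-ethynyl-1,2-bis(TBSO)benzene
Conditions: TMSCHN2, LDA, THF, −78 °C → rt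
Reagents that add atoms: trimethylsilyldiazomethane, C[Si](C)(C)C=[N+]=[N-]
Why: Colvin rearrangement: lithiated trimethylsilyldiazomethane adds to the aldehyde, Peterson-type loss of silanolate and then of N2 gives an alkylidene carbene whose 1,2-hydrogen shift gives the terminal alkyne, without the carbonate/methanol medium that would strip aryl silyl ethers.

Step 3
Reactants: 4 5-bromoresorcinol (5-bromobenzene-1,3-diol)
Product: 5 1-bromo-3,5-bis(TBSO)benzene
Conditions: TBSCl (2.4 equiv), imidazole, DMF, rt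
Reagents that add atoms: tert-butyldimethylsilyl chloride, CC(C)(C)[Si](C)(C)Cl
Why: Standard phenol silylation, as in step 1; the aryl bromide is untouched.

Step 4
Reactants: 3 4-ethynyl-1,2-bis(TBSO)benzene; 5 1-bromo-3,5-bis(TBSO)benzene
Product: 6 1,2-bis(TBSO)-4-{[3,5-bis(TBSO)phenyl]ethynyl}benzene (tetrasilyl diarylalkyne)
Conditions: PdCl2(PhCN)2 (3 mol %), P(t-Bu)3·HBF4 (6 mol %), CuI (2 mol %), i-Pr2NH, dioxane, rt
Reagents that add atoms: none
Why: Sonogashira coupling; the bulky, electron-rich phosphine allows oxidative addition of the aryl bromide to zerovalent palladium at room temperature and the amine base leaves the four aryl silyl ethers intact.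

Step 5
Reactants: 7 3,5-dihydroxybenzaldehyde
Product: 8 3-(TBSO)-5-hydroxybenzaldehyde
Conditions: TBSCl (1.0 equiv), imidazole, DMF, 0 °C
Reagents that add atoms: tert-butyldimethylsilyl chloride, CC(C)(C)[Si](C)(C)Cl
Why: Statistical monosilylation of a symmetrical resorcinol with one equivalent of TBSCl; the polarity differences between diol, mono-ether and bis-ether make separation simple and the other two components can be recycled.

Step 6
Reactants: 6 tetrasilyl diarylalkyne; 8 3-(TBSO)-5-hydroxybenzaldehyde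
Product: 9 3-{(Z)-1-[3,4-bis(TBSO)phenyl]-2-[3,5-bis(TBSO)phenyl]ethenyloxy}-5-(TBSO)benzaldehyde (O and ring C on the same side of the double bond)
Conditions: [{Au(IPr)}2(μ-OH)]BF4 (2 mol %), dry toluene, 80–100 °C
Reagents that add atoms: none
Why: Gold-catalysed intermolecular hydrophenoxylation of a diarylalkyne (the digold hydroxide supplies a gold phenoxide and a π-activated alkyne): outer-sphere anti addition gives the (Z)-enol ether, and oxygen goes to the alkyne carbon next to ring B because the para-silyloxy group there stabilises the developing positive charge, whereas the two meta-silyloxy groups of ring C do not.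

Step 7
Reactants: 9 (Z)-enol ether aldehyde; 10 1-aminoindane (the enantiomer that gives (2R,3S)-13 in step 8)
Product: 11 (E)-N-(indan-1-yl)aldimine of 9
Conditions: 10 (1.05 equiv), 4 Å molecular sieves, toluene, rt; filtered, evaporated, used as such
Reagents that add atoms: none
Why: Simple imine condensation driven by molecular sieves; enol ether and silyl ethers are inert to a primary amine at room temperature, and the E aldimine places the auxiliary stereocentre next to the future metal binding site.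

Step 8
Reactants: 11 (E)-N-(indan-1-yl)aldimine of 9
Product: 13 (2R,3S)-cis-2-[3,4-bis(TBSO)phenyl]-3-[3,5-bis(TBSO)phenyl]-6-(TBSO)-2,3-dihydrobenzofuran-4-carbaldehyde, via cyclised aldimine 12 (not isolated)
Conditions: [RhCl(coe)2]2 (10 mol %), FcPCy2 (30 mol %), toluene, 75–100 °C; then 1 M HCl, THF, rt
Reagents that add atoms: water, O
Why: The aldimine nitrogen binds monovalent rhodium, which adds oxidatively into the C3a–H bond of ring A; the tethered C2=C3 bond inserts into Rh–H with H going to C2 and Rh to C3, and C–C reductive elimination from the six-membered rhodacycle (Rh, C3a, C7a, O1, C2, C3) forms C3–C3a. The closest known reaction type is the chelation-assisted (Murai-type) intramolecular hydroarylation of meta-tethered alkenes by aromatic imines with [RhCl(coe)2]2 and ferrocenyl dialkylphosphines, documented with chiral N-substituents for 3-aryloxycinnamates that give 2-aryl-2,3-dihydrobenzofuran-3-carboxylates; here the ester on the distal alkene carbon is replaced by an aryl group. The single ring closed is the dihydrofuran ring, formally 5-endo-trig, which is feasible because the bond is made by reductive elimination within a metallacycle and not by direct attack on the alkene. H and C3a are delivered to the same face of the (Z)-alkene, which fixes C2 and C3 as cis, and the face, hence 3S, is selected by the stereocentre of the aminoindane unit on the rhodium-bound nitrogen. Site selectivity among the three C–H bonds of ring A is needed: the one between the two oxygens cannot be reached from the chelate, and metalation at the other position ortho to the imine is reversible and has no alkene within reach, so only C3a–H is productive. Aqueous acid then cleaves the aldimine, returns the auxiliary and uncovers the formyl group for step 11.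

Step 9
Reactants: 13 (2R,3S)-cis aldehyde
Product: 14 (2S,3S)-trans-2-[3,4-bis(TBSO)phenyl]-3-[3,5-bis(TBSO)phenyl]-6-(TBSO)-2,3-dihydrobenzofuran-4-carbaldehyde
Conditions: TFA, dry CH2Cl2, 0 °C → rt
Reagents that add atoms: none
Why: Acid-mediated epimerisation of a cis-2-aryl-2,3-dihydrobenzofuran: reversible heterolysis of C2–O1 gives a benzylic cation stabilised by the para-silyloxy group of ring B, and rotation about C2–C3 followed by re-closure by the ring A phenol leads to the thermodynamically favoured trans isomer (2S), while C3 is untouched and now controls C2 and the anhydrous acid spares the aryl TBS ethers.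

Step 10
Reactants: 15 diethyl (4-hydroxybenzyl)phosphonate
Product: 16 diethyl [4-(TBSO)benzyl]phosphonate
Conditions: TBSCl, imidazole, DMF, rt
Reagents that add atoms: tert-butyldimethylsilyl chloride, CC(C)(C)[Si](C)(C)Cl
Why: Standard phenol silylation; the phosphonate ester is inert.

Step 11
Reactants: 14 (2S,3S)-trans aldehyde; 16 diethyl [4-(TBSO)benzyl]phosphonate
Product: 17 penta-O-TBS-scirpusin A ((2S,3S), E-stilbene)
Conditions: 16, NaHMDS, THF, −78 °C; then 14, −78 °C → rt
Reagents that add atoms: none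
Why: Horner–Wadsworth–Emmons olefination of an aryl aldehyde with a benzylic phosphonate is reliably E-selective; pre-forming the anion with a non-nucleophilic amide base avoids attack on the silyl ethers, and addition to the aldehyde is faster than deprotonation at C3.

Step 12
Reactants: 17 penta-O-TBS-scirpusin A
Product: 18 scirpusin A
Conditions: TBAF (6 equiv), AcOH (6 equiv), THF, 0 °C, argon
Reagents that add atoms: none
Why: Fluoride-induced cleavage of the five aryl silyl ethers; the acetic acid buffer keeps the liberated para-phenol of ring B from opening the C2–O1 bond as a quinone methide and protects the catechol from base-promoted air oxidation, and neither the stilbene nor the stereocentres are affected.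

**Compound list**

1 | 3,4-dihydroxybenzaldehyde | O=Cc1ccc(O)c(O)c1 | starting material
2 | 3,4-bis(TBSO)benzaldehyde | O=Cc1ccc(O[Si](C)(C)C(C)(C)C)c(O[Si](C)(C)C(C)(C)C)c1 | intermediate
3 | 4-ethynyl-1,2-bis(TBSO)benzene | C#Cc1ccc(O[Si](C)(C)C(C)(C)C)c(O[Si](C)(C)C(C)(C)C)c1 | intermediate
4 | 5-bromoresorcinol | Oc1cc(O)cc(Br)c1 | starting material
5 | 1-bromo-3,5-bis(TBSO)benzene | Brc1cc(O[Si](C)(C)C(C)(C)C)cc(O[Si](C)(C)C(C)(C)C)c1 | intermediate
6 | 1,2-bis(TBSO)-4-{[3,5-bis(TBSO)phenyl]ethynyl}benzene | CC(C)(C)[Si](C)(C)Oc1ccc(C#Cc2cc(O[Si](C)(C)C(C)(C)C)cc(O[Si](C)(C)C(C)(C)C)c2)cc1O[Si](C)(C)C(C)(C)C | intermediate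
7 | 3,5-dihydroxybenzaldehyde | O=Cc1cc(O)cc(O)c1 | starting material
8 | 3-(TBSO)-5-hydroxybenzaldehyde | O=Cc1cc(O)cc(O[Si](C)(C)C(C)(C)C)c1 | intermediate
9 | 3-{(Z)-1-[3,4-bis(TBSO)phenyl]-2-[3,5-bis(TBSO)phenyl]ethenyloxy}-5-(TBSO)benzaldehyde | O=Cc1cc(O[Si](C)(C)C(C)(C)C)cc(O/C(c2ccc(O[Si](C)(C)C(C)(C)C)c(O[Si](C)(C)C(C)(C)C)c2)=C\c2cc(O[Si](C)(C)C(C)(C)C)cc(O[Si](C)(C)C(C)(C)C)c2)c1 | intermediate
10 | 1-aminoindane (one enantiomer; drawn without its configuration here and in all its aldimines) | NC1CCc2ccccc12 | starting material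
11 | (E)-N-(indan-1-yl)aldimine of 9 | c1ccc2c(c1)CCC2/N=C/c1cc(O[Si](C)(C)C(C)(C)C)cc(O/C(c2ccc(O[Si](C)(C)C(C)(C)C)c(O[Si](C)(C)C(C)(C)C)c2)=C\c2cc(O[Si](C)(C)C(C)(C)C)cc(O[Si](C)(C)C(C)(C)C)c2)c1 | intermediate
12 | cyclised aldimine, (E)-N-(indan-1-yl)aldimine of 13 (2R,3S, cis) | c1ccc2c(c1)CCC2/N=C/c1cc(O[Si](C)(C)C(C)(C)C)cc2c1[C@H](c1cc(O[Si](C)(C)C(C)(C)C)cc(O[Si](C)(C)C(C)(C)C)c1)[C@H](c1ccc(O[Si](C)(C)C(C)(C)C)c(O[Si](C)(C)C(C)(C)C)c1)O2 | intermediate
13 | (2R,3S)-cis-2-[3,4-bis(TBSO)phenyl]-3-[3,5-bis(TBSO)phenyl]-6-(TBSO)-2,3-dihydrobenzofuran-4-carbaldehyde | O=Cc1cc(O[Si](C)(C)C(C)(C)C)cc2c1[C@H](c1cc(O[Si](C)(C)C(C)(C)C)cc(O[Si](C)(C)C(C)(C)C)c1)[C@H](c1ccc(O[Si](C)(C)C(C)(C)C)c(O[Si](C)(C)C(C)(C)C)c1)O2 | intermediate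
14 | (2S,3S)-trans-2-[3,4-bis(TBSO)phenyl]-3-[3,5-bis(TBSO)phenyl]-6-(TBSO)-2,3-dihydrobenzofuran-4-carbaldehyde | O=Cc1cc(O[Si](C)(C)C(C)(C)C)cc2c1[C@H](c1cc(O[Si](C)(C)C(C)(C)C)cc(O[Si](C)(C)C(C)(C)C)c1)[C@@H](c1ccc(O[Si](C)(C)C(C)(C)C)c(O[Si](C)(C)C(C)(C)C)c1)O2 | intermediate
15 | diethyl (4-hydroxybenzyl)phosphonate | CCOP(=O)(Cc1ccc(O)cc1)OCC | starting material
16 | diethyl [4-(TBSO)benzyl]phosphonate | CCOP(=O)(Cc1ccc(O[Si](C)(C)C(C)(C)C)cc1)OCC | intermediate
17 | penta-O-TBS-scirpusin A | CC(C)(C)[Si](C)(C)Oc1ccc(/C=C/c2cc(O[Si](C)(C)C(C)(C)C)cc3c2[C@H](c2cc(O[Si](C)(C)C(C)(C)C)cc(O[Si](C)(C)C(C)(C)C)c2)[C@@H](c2ccc(O[Si](C)(C)C(C)(C)C)c(O[Si](C)(C)C(C)(C)C)c2)O3)cc1 | intermediate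
18 | scirpusin A, (2S,3S) | Oc1ccc(/C=C/c2cc(O)cc3c2[C@H](c2cc(O)cc(O)c2)[C@@H](c2ccc(O)c(O)c2)O3)cc1 | target

**Totals**

- Total step count: 12.
- Longest linear sequence: 9 steps (1, 2, 4, 6, 7, 8, 9, 11, 12).

**Steps most likely to fail**

**1. Step 8.**
- What may go wrong: the hindered, electron-rich diaryl-substituted double bond may insert into the rhodium hydride only slowly. E/Z isomerisation may run in competition, and the facial bias from the auxiliary may be insufficient. Crystallisation of 14 is the point at which enantiomeric purity could be raised.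
- Fallback idea: ring C is brought in after the closure. The closure is moved to an acrylate-type enol ether, the class for which it is documented, and ring C is attached afterwards by decarboxylative arylation.
- Where it sets out and returns: it sets out from alkyne 3 (with phenol 8 and bromide 5) and comes back at aldehyde 14, passing over step 9.
- Alkyne 3 is lithiated (n-BuLi, THF, −78 °C) and quenched with methyl chloroformate to give methyl 3-[3,4-bis(TBSO)phenyl]propynoate F1.
- Phenol 8 is added under the gold conditions of step 6, now to a Michael-polarised alkyne, to give the methyl (Z)-3-aryloxycinnamate F2.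
- Condensation with 1-aminoindane gives the aldimine F3. The enantiomer of the auxiliary that gives 2S is used because the centre that lasts is now C2.
- [RhCl(coe)2]2/FcPCy2 closes F3 to the cyclised ester aldimine F4, and aqueous acid gives the cis (2S,3R) ester aldehyde F5.
- Me3SnOH (1,2-dichloroethane, 80 °C) gives the carboxylic acid F6, and N-hydroxyphthalimide/DIC gives the N-acyloxyphthalimide F7.
- NiCl2·glyme/4,4'-di-tert-butyl-2,2'-bipyridine then couples F7 in a decarboxylative Negishi arylation with [3,5-bis(TBSO)phenyl]zinc chloride F8, made from 5 with n-BuLi and then ZnCl2.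
- The planar C3 radical should be arylated on the face away from ring B, which gives trans 14.

**2. Step 6.**
- What may go wrong: regiocontrol may be insufficient in the addition of the phenol across an alkyne that is only moderately polarised, and traces of water may cause competing hydration.
- Fallback idea: the position of the oxygen is fixed by a ketone instead of by alkyne polarisation.
- Where it sets out and returns: it sets out from alkyne 3 and bromide 5 and comes back at enol ether 9.
- Markovnikov hydration of 3 ([Au(IPr)Cl]/AgSbF6, dioxane/water) gives 3,4-bis(TBSO)acetophenone F9.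
- Palladium-catalysed ketone α-arylation with 5 (Pd2(dba)3, Xantphos, K3PO4, toluene, 80 °C) gives the deoxybenzoin F10.
- KHMDS/PhNTf2 (THF, −78 °C) traps the Z enolate as the (Z)-enol triflate F11.
- Palladium-catalysed C–O coupling of F11 with phenol 8 (Pd2(dba)3, 2-(di-tert-butylphosphino)biphenyl, K3PO4, toluene) should give 9 with retention of geometry.

**3. Step 9.**
- What may go wrong: loss of the C3 proton or aryl migration from the ring-opened cation would erode the configuration at C3. Acid-induced loss of silyl groups is also possible.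
- Fallback idea: the trans relationship is encoded in the alkene geometry, so no epimerisation is needed.
- Where it sets out and returns: it sets out from alkyne 6 and phenol 8 and comes back at aldehyde 14.
- Copper-catalysed syn hydroboration of 6 (CuCl, Xantphos, catalytic NaOt-Bu, B2pin2, MeOH, THF, rt) gives the (Z)-alkenyl pinacol boronate F12. Copper goes next to the electron-poorer ring C and boron next to ring B.
- Chan–Lam coupling with 8 (Cu(OAc)2, Et3N, 4 Å molecular sieves, CH2Cl2, air) proceeds with retention and gives the (E)-enol ether aldehyde F13, in which rings B and C are cis.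
- Condensation with 10 (enantiomer chosen for the 2S,3S configuration of 14) gives the (E)-enol ether aldimine F14.
- The syn hydroarylation of step 8 now gives the trans cyclised aldimine F15 directly, and this is hydrolysed to 14.

**Further compounds**

F1 | step 8 | methyl 3-[3,4-bis(TBSO)phenyl]propynoate | COC(=O)C#Cc1ccc(O[Si](C)(C)C(C)(C)C)c(O[Si](C)(C)C(C)(C)C)c1
F2 | step 8 | methyl (Z)-3-[3,4-bis(TBSO)phenyl]-3-[3-formyl-5-(TBSO)phenoxy]prop-2-enoate | O=Cc1cc(O[Si](C)(C)C(C)(C)C)cc(O/C(c2ccc(O[Si](C)(C)C(C)(C)C)c(O[Si](C)(C)C(C)(C)C)c2)=C\C(=O)OC)c1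
F3 | step 8 | (E)-N-(indan-1-yl)aldimine of F2 | c1ccc2c(c1)CCC2/N=C/c1cc(O[Si](C)(C)C(C)(C)C)cc(O/C(c2ccc(O[Si](C)(C)C(C)(C)C)c(O[Si](C)(C)C(C)(C)C)c2)=C\C(=O)OC)c1
F4 | step 8 | cyclised ester aldimine, (2S,3R)-cis | c1ccc2c(c1)CCC2/N=C/c1cc(O[Si](C)(C)C(C)(C)C)cc2c1[C@@H](C(=O)OC)[C@@H](c1ccc(O[Si](C)(C)C(C)(C)C)c(O[Si](C)(C)C(C)(C)C)c1)O2
F5 | step 8 | methyl (2S,3R)-cis-2-[3,4-bis(TBSO)phenyl]-4-formyl-6-(TBSO)-2,3-dihydrobenzofuran-3-carboxylate | O=Cc1cc(O[Si](C)(C)C(C)(C)C)cc2c1[C@@H](C(=O)OC)[C@@H](c1ccc(O[Si](C)(C)C(C)(C)C)c(O[Si](C)(C)C(C)(C)C)c1)O2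
F6 | step 8 | (2S,3R)-2-[3,4-bis(TBSO)phenyl]-4-formyl-6-(TBSO)-2,3-dihydrobenzofuran-3-carboxylic acid | O=Cc1cc(O[Si](C)(C)C(C)(C)C)cc2c1[C@@H](C(=O)O)[C@@H](c1ccc(O[Si](C)(C)C(C)(C)C)c(O[Si](C)(C)C(C)(C)C)c1)O2
F7 | step 8 | N-acyloxyphthalimide (redox-active ester) of F6 | O=Cc1cc(O[Si](C)(C)C(C)(C)C)cc2c1[C@@H](C(=O)ON1C(=O)c3ccccc3C1=O)[C@@H](c1ccc(O[Si](C)(C)C(C)(C)C)c(O[Si](C)(C)C(C)(C)C)c1)O2
F8 | step 8 | [3,5-bis(TBSO)phenyl]zinc chloride | Cl[Zn]c1cc(O[Si](C)(C)C(C)(C)C)cc(O[Si](C)(C)C(C)(C)C)c1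
F9 | step 6 | 3,4-bis(TBSO)acetophenone | CC(=O)c1ccc(O[Si](C)(C)C(C)(C)C)c(O[Si](C)(C)C(C)(C)C)c1
F10 | step 6 | 1-[3,4-bis(TBSO)phenyl]-2-[3,5-bis(TBSO)phenyl]ethan-1-one | O=C(Cc1cc(O[Si](C)(C)C(C)(C)C)cc(O[Si](C)(C)C(C)(C)C)c1)c1ccc(O[Si](C)(C)C(C)(C)C)c(O[Si](C)(C)C(C)(C)C)c1
F11 | step 6 | (Z)-1-[3,4-bis(TBSO)phenyl]-2-[3,5-bis(TBSO)phenyl]ethenyl trifluoromethanesulfonate | O=S(=O)(O/C(c1ccc(O[Si](C)(C)C(C)(C)C)c(O[Si](C)(C)C(C)(C)C)c1)=C\c1cc(O[Si](C)(C)C(C)(C)C)cc(O[Si](C)(C)C(C)(C)C)c1)C(F)(F)F
F12 | step 9 | (Z)-2-{1-[3,4-bis(TBSO)phenyl]-2-[3,5-bis(TBSO)phenyl]ethenyl}-4,4,5,5-tetramethyl-1,3,2-dioxaborolane | CC1(C)OB(OC1(C)C)/C(c1ccc(O[Si](C)(C)C(C)(C)C)c(O[Si](C)(C)C(C)(C)C)c1)=C/c1cc(O[Si](C)(C)C(C)(C)C)cc(O[Si](C)(C)C(C)(C)C)c1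
F13 | step 9 | 3-{(E)-1-[3,4-bis(TBSO)phenyl]-2-[3,5-bis(TBSO)phenyl]ethenyloxy}-5-(TBSO)benzaldehyde | O=Cc1cc(O[Si](C)(C)C(C)(C)C)cc(O/C(c2ccc(O[Si](C)(C)C(C)(C)C)c(O[Si](C)(C)C(C)(C)C)c2)=C/c2cc(O[Si](C)(C)C(C)(C)C)cc(O[Si](C)(C)C(C)(C)C)c2)c1
F14 | step 9 | (E)-N-(indan-1-yl)aldimine of F13 | c1ccc2c(c1)CCC2/N=C/c1cc(O[Si](C)(C)C(C)(C)C)cc(O/C(c2ccc(O[Si](C)(C)C(C)(C)C)c(O[Si](C)(C)C(C)(C)C)c2)=C/c2cc(O[Si](C)(C)C(C)(C)C)cc(O[Si](C)(C)C(C)(C)C)c2)c1
F15 | step 9 | trans cyclised aldimine, (E)-N-(indan-1-yl)aldimine of 14 | c1ccc2c(c1)CCC2/N=C/c1cc(O[Si](C)(C)C(C)(C)C)cc2c1[C@H](c1cc(O[Si](C)(C)C(C)(C)C)cc(O[Si](C)(C)C(C)(C)C)c1)[C@@H](c1ccc(O[Si](C)(C)C(C)(C)C)c(O[Si](C)(C)C(C)(C)C)c1)O2
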